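Remark: the terpene half is numbered as a eudesmane (C1–C15; α/β refer to the decalin with the angular C14 methyl β) and the chromene carries primed locants; the carbinol carbon C4' of 13 and 18 is carried as a mixture of epimers, because it becomes trigonal again before the target is reached.

## Structural features

The target is a 5',7',8'-trimethoxy-2'-phenyl-4'H-chromene whose C4' is bonded to C1 of a eudesmane. The eudesmane is a trans-fused decalin (rings A and B) with the angular methyl on the quaternary C10, a tertiary carbinol at C4 (4α-OH, 4β-CH3) and an isopropenyl group on C7. There are six stereocentres: C1, C10, C5 and C4 are contiguous around ring A, C7 stands alone on ring B, and C4' lies outside the decalin but directly on C1, next to the quaternary C10. The C1 substituent, the C7 isopropenyl group and the C4 hydroxyl are all equatorial, so C1 keeps its configuration even while a carbonyl group sits on C4'. The fragile parts are the 4H-chromene (a cyclic aryl enol ether with a doubly activated C4'–H), the tertiary alcohol (elimination under acid) and the isopropenyl group (a second alkene in every electrophilic step). The real difficulty is threefold: the quaternary C10 flanked by the stereocentres C1 and C5, the C1–C4' bond that joins two stereocentres, and the need to single out one of four aryl oxygens as the ring oxygen O1'. The key step exploits ring A (C1, C2, C3, C4, C5, C10): with a C3=C4 double bond (the latent C4 carbinol) and C4' as a ketone it is a cyclohexene retron with C1=C10 as activated dienophile. With C6–C9 as tether, one intramolecular [4+2] closes rings A and B and sets C1, C5 and C10 under the control of C7, which (R)-limonene supplies.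

## Logic of the disconnections

**22 ⇒ 21.** The enol ether C2'=C3' is returned to C2'(OCH3)–C3'H2 by formal addition of methanol. The enol ether is the most acid- and oxidation-sensitive part and is best made last, and the ketal is the natural product of a [4+2] closure of the pyran. The forward step must lose methanol without ionising the C4 carbinol.

**21 ⇒ 18 + 19 (through 20).** The bonds C4'–C3' and O1'–C2' are cut. They lie in a six-membered ring whose oxygen sits on an arene ortho to C4', which is the retron of a hetero-Diels–Alder addition of an o-quinone methide. The cut removes nine carbons and one ring and leaves a benzylic alcohol with a free ortho phenol. The forward step must form 20 without strong acid, trap it faster than it tautomerises, and bring 19 onto the face of C4' that is turned away from C10.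

**18 ⇒ 17 ⇒ 16.** No skeletal bond is cut. The C3–H and C4'–H bonds are removed first (back to the 3α,4α-epoxide and the ketone of 17), then the two C–O bonds of the epoxide (back to C3=C4 of 16). A tertiary carbinol with α oxygen next to a CH2 is the hydride-opened form of the α-epoxide of a trisubstituted alkene, and the same hydride creates the benzylic alcohol. C4 ceases to be a stereocentre and ring A regains the alkene that a cycloaddition leaves behind. The peracid must choose C3=C4 over the isopropenyl group and the α face; the hydride must enter at C3.

**16 ⇒ 15.** The O–CH3 bond on the oxygen that becomes O1' is restored. Four like ethers let the arene come from the symmetric 9 and keep a phenol out of the organoaluminium chemistry. The forward cleavage must pick the one methoxy group that lies between the carbonyl and another methoxy group.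

**15 ⇒ 14.** The bonds C1–C2 and C5–C10 are cut. This opens both rings at once, removes C1, C5 and C10 as stereocentres and turns the quaternary C10 into an alkene carbon. A bicycle with four stereocentres becomes an acyclic triene with one. The forward step needs E geometry at C1=C10 and C4=C5, the aroyl-endo transition state, and a chair-like tether with the isopropenyl group equatorial.

**14 ⇒ 13 ⇒ 8 + 11 (through 12).** After the ketone is returned to the carbinol, C1–C4' and C10–C14 are cut. A trisubstituted (E)-alkenyl carbinol is what syn methylmetalation of a terminal alkyne followed by aldehyde addition gives, and this is the most dependable source of the E geometry. The aryl half becomes 11 and the terpene half 8. The carbometalation must ignore the diene and the isopropenyl group, and the alkenyl metal must add to a hindered, electron-rich aldehyde.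

**11 ⇒ 9 (through 10).** The aryl–CHO bond is cut. Only two, equivalent, positions of 9 are free, so an ordinary electrophilic formylation suffices.

**8 ⇒ 6 (through 7).** The triple bond C1≡C10 is returned to a methyl ketone (C10=O, C1H3). That ketone is what ring cleavage of 1 leaves. The forward step needs kinetic enolisation towards the methyl group.

**6 ⇒ 5 ⇒ 4.** C2=C3 is cut first, then C4=C5. Each is an olefination of an aldehyde; the second cut corresponds to a stabilised ylide, which sets the (E)-trisubstituted C4=C5 and tells aldehyde from ketone. In the forward methylenation the enal must react before the methyl ketone.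

**4 ⇒ 2 ⇒ 1 (through 3).** The ketone carbon (C10) and the aldehyde carbon (C5) are reconnected to a ring alkene. The 1,6-dicarbonyl pattern with an isopropenyl-bearing stereocentre is the cleaved form of the enantiopure 1, so C7 comes with the right absolute configuration. Oxidation must occur at the ring alkene only.

## Other disconnections considered

**Alternative 1:** The cut is C9–C10 of ring B. The forward key step would be a 6-endo-trig radical closure under tin hydride chain conditions. The precursor is iodide A2, made by C-alkylation of Hagemann's ester A1 at its α-carbon (the future C5) with an enantiopure four-carbon chain that carries C7 as an acetyl ketal. The primary C9 radical adds to the β-carbon C10 of the enone, and the α-keto radical at C5 takes up hydrogen to give decalone A3.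
- In its favour: ring A is bought ready-made; a radical forms the quaternary centre with little regard for crowding and tolerates ketal and ester; the C4 ketone of A3 is a direct handle on the carbinol carbon.
- Against it here: only one ring and one C–C bond are formed. C10 is set under two separate influences (the epimerisable C1 ester and the C7 side chain), and C5 depends on hydrogen delivery or on a later equilibration that is only modestly biased towards the trans fusion in a 10-methyl-1-decalone. The C7 stereocentre needs its own enantioselective chain synthesis.
- After A3 three exchanges remain: ester to aryl ketone, ketal to isopropenyl, and C4 ketone to the 4α-carbinol. Direct methyl addition is expected from the α face, anti to the angular methyl, which would give the 4-epimer, so a methylenation, epoxidation and hydride detour would be needed.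
- Comparison: in functional-group tolerance the radical closure is the equal of the cycloaddition, and it is better in one respect, because no acid-sensitive diene meets a Lewis acid and no geometrically pure trisubstituted enone is required. On structure the chosen plan is ahead, since it closes both rings and fixes C1, C5 and C10 together with the aryl ketone already in place. On step economy the alternative is expected to be longer.

**Alternative 2:** The cut is the pair C4'–C3' and O1'–C2', made the centre of the plan. The aryl tert-butyl carbonate A4 (the 4α-hydroxy aryl ketone with its ortho phenol as O-Boc) would be treated with one equivalent of a hydride donor at low temperature in the presence of α-methoxystyrene A5 (identical with 19). The benzylic alkoxide takes over the Boc group, which is then expelled, and the o-quinone methide A6 (identical with 20) adds A5 to give ketal A7 (identical with 21).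
- In its favour: it is the shortest convergent union of the two halves. The quinone methide arises under basic conditions far below room temperature, where neither the hydrogen shift to a vinyl phenol nor ionisation of the tertiary alcohol is to be feared, and the low temperature should help the facial selectivity at C4'. On this point it is better than the thermal dehydration of step 13.
- Against it: it forms one ring and one lasting stereocentre and says nothing about the decalin, which would still have to be made, most probably by the cycloaddition chosen here. A4 needs the C4 carbinol while C4' is still a ketone, which the epoxide and hydride sequence cannot deliver without a re-oxidation. The Boc group costs a step. The hydride must be dosed exactly, since an excess would reduce A6 at C4'.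
- Comparison: on the bond set the two plans are equal, because the chosen endgame makes the same two bonds from the same partners. The alternative is better in the mildness of the quinone methide generation. The chosen plan is better in step economy (ketone and epoxide reduced in one operation, no protecting group) and in the weight of its key step (two rings, three stereocentres).

**Alternative 3:** The cut is O1'–C8a'. The phenyl ketone–quinone A8 (C4' already bonded to a 5-methoxy-1,4-benzoquinone) would enolise, the enol oxygen would add to the quinone carbon C8a' in a 6-endo conjugate addition, and tautomerisation would give the chromene hydroquinone A9. Two O-methylations would complete 22.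
- In its favour: no ortho oxygen has to be singled out by demethylation, since O1' arrives in the ring closure itself; on this point it is better than the chosen plan. The chromene enol ether forms directly without a ketal, and the closure needs neither heat nor strong acid.
- Against it: no stereocentre is created, so C4' must be set beforehand in an open-chain setting. The C4'–H of A8 is α to the quinone and can tautomerise to a quinone methide, which threatens that stereocentre. A9 is an electron-rich hydroquinone that reoxidises easily and needs two methylations beside a tertiary alcohol. The arene would have to enter with a different oxidation pattern and be oxidised to the quinone late, with two alkenes present.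
- Comparison: on structure it solves only the heterocycle and leaves the decalin to another method. On mechanism it is equal in the mildness of the closure and better in the regiochemical certainty about O1', but weaker in stereocontrol at C4'. On step economy it loses through the redox adjustments and the methylations.

Key step: step 9

## Route

Step 1
Reactants: 1 (R)-limonene
Product: 2 (4R)-limonene 1,2-oxide (cis/trans mixture at C1/C2)
Conditions: mCPBA (1.0 equiv), NaHCO3, CH2Cl2, 0 °C
Reagents that add atoms: mCPBA (3-chloroperoxybenzoic acid), OOC(=O)c1cccc(Cl)c1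
Why: Prilezhaev epoxidation; the trisubstituted ring alkene is more nucleophilic than the 1,1-disubstituted isopropenyl group, so one equivalent of peracid should go to the ring. The two epoxide stereocentres are erased in step 2, so the diastereomer mixture is of no consequence.

Step 2
Reactants: 2 (4R)-limonene 1,2-oxide
Product: 4 (3R)-6-oxo-3-(prop-1-en-2-yl)heptanal, via limonene-1,2-diol 3 (not isolated)
Conditions: H5IO6 (1.2 equiv), THF/H2O, 0 °C → rt
Reagents that add atoms: water, O
Why: Acid-assisted hydrolysis of the epoxide to the diol and Malaprade glycol cleavage in the same flask should give the ketone at the former tertiary carbon and the aldehyde at the secondary one. The stereocentre is β to the aldehyde and is not touched.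

Step 3
Reactants: 4 (3R)-6-oxo-3-(prop-1-en-2-yl)heptanal
Product: 5 (2E,5R)-2-methyl-8-oxo-5-(prop-1-en-2-yl)non-2-enal
Conditions: Ph3P=C(CH3)CHO (1.15 equiv), PhMe, 80 °C
Reagents that add atoms: 2-(triphenylphosphoranylidene)propanal, CC(C=O)=P(c1ccccc1)(c1ccccc1)c1ccccc1
Why: Wittig reaction with a stabilised ylide, which attacks the aldehyde and leaves the methyl ketone alone and which should give the (E)-trisubstituted C4=C5 under thermodynamic control of the oxaphosphetane breakdown.

Step 4
Reactants: 5 (2E,5R)-2-methyl-8-oxo-5-(prop-1-en-2-yl)non-2-enal
Product: 6 (5R,7E)-8-methyl-5-(prop-1-en-2-yl)deca-7,9-dien-2-one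
Conditions: Ph3PCH3Br (1.05 equiv), KOt-Bu (1.0 equiv), THF, 0 °C; then 5, −78 → −20 °C
Reagents that add atoms: methyltriphenylphosphonium bromide, C[P+](c1ccccc1)(c1ccccc1)c1ccccc1.[Br-]
Why: Wittig methylenation; the non-stabilised ylide reacts with an aldehyde at −78 °C, where a methyl ketone is still inert, so one equivalent at low temperature should convert the enal only. The C4=C5 geometry is not touched.

Step 5
Reactants: 6 (5R,7E)-8-methyl-5-(prop-1-en-2-yl)deca-7,9-dien-2-one
Product: 8 (3E,6R)-3-methyl-6-(prop-1-en-2-yl)deca-1,3-dien-9-yne, via enol phosphate 7 (not isolated)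
Conditions: LiN(i-Pr)2 (1.1 equiv), THF, −78 °C; ClP(O)(OEt)2, −78 °C → rt; LiN(i-Pr)2 (2.5 equiv), −78 °C → rt
Reagents that add atoms: diethyl chlorophosphate, CCOP(=O)(Cl)OCC (its atoms stand in 7 only and leave again)
Why: Kinetic deprotonation at the methyl group, O-phosphorylation and base-induced β-elimination of the terminal enol phosphate (the methyl ketone to alkyne protocol) should give the terminal alkyne. The diene and the remote stereocentre are inert to the amide base at low temperature.

Step 6
Reactants: 9 1,2,3,5-tetramethoxybenzene
Product: 11 2,3,4,6-tetramethoxybenzaldehyde, via aryl iminium chloride 10 (not isolated)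
Conditions: POCl3 (1.2 equiv), DMF, 0 °C → rt; then aq. NaOAc
Reagents that add atoms: N,N-dimethylformamide, CN(C)C=O; water, O
Why: Vilsmeier–Haack formylation of a highly activated arene whose only two free positions are equivalent, so a single aldehyde should result after hydrolysis of the iminium salt.

Step 7
Reactants: 8 (3E,6R)-3-methyl-6-(prop-1-en-2-yl)deca-1,3-dien-9-yne; 11 2,3,4,6-tetramethoxybenzaldehyde
Product: 13 (2E,6R,8E)-3,9-dimethyl-6-(prop-1-en-2-yl)-1-(2,3,4,6-tetramethoxyphenyl)undeca-2,8,10-trien-1-ol (both C1 epimers), via alkenylalane 12 (not isolated)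
Conditions: Me3Al (2.5 equiv), Cp2ZrCl2 (0.25 equiv), CH2Cl2, 0 °C → rt; volatiles removed; then 11, CH2Cl2, −78 → 0 °C
Reagents that add atoms: trimethylaluminium, C[Al](C)C
Why: Negishi zirconium-catalysed methylalumination adds CH3 and Al syn across the terminal alkyne with aluminium on the terminal carbon, which fixes the E geometry of C1=C10; the alkenyl–aluminium bond then adds to the aldehyde. Alkenes and the conjugated diene are carbometalated far more slowly than a terminal alkyne, and the new carbinol centre is left uncontrolled because it is oxidised in step 8.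

Step 8
Reactants: 13 (2E,6R,8E)-3,9-dimethyl-6-(prop-1-en-2-yl)-1-(2,3,4,6-tetramethoxyphenyl)undeca-2,8,10-trien-1-ol
Product: 14 (2E,6R,8E)-3,9-dimethyl-6-(prop-1-en-2-yl)-1-(2,3,4,6-tetramethoxyphenyl)undeca-2,8,10-trien-1-one
Conditions: Dess–Martin periodinane (1.3 equiv), NaHCO3, CH2Cl2, 0 °C → rt
Reagents that add atoms: none
Why: Dess–Martin oxidation of an allylic, benzylic alcohol under buffered conditions, which should avoid ionisation of the electron-rich carbinol and leave both the E-enone geometry and the diene intact.

Step 9
Reactants: 14 (2E,6R,8E)-3,9-dimethyl-6-(prop-1-en-2-yl)-1-(2,3,4,6-tetramethoxyphenyl)undeca-2,8,10-trien-1-one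
Product: 15 1β-(2,3,4,6-tetramethoxybenzoyl)eudesma-3,11-diene (5α-H, 7β-isopropenyl, 10β-methyl)
Conditions: Me2AlCl (1.5–2.0 equiv), CH2Cl2, −78 → 0 °C
Reagents that add atoms: none
Why: Me2AlCl binds the ketone oxygen (the two flanking methoxy groups twist the arene out of conjugation, so the enone carries the LUMO) and the enone adds across the diene termini in one concerted, asynchronous, suprafacial [4+2] step; the closest known reaction type is the Lewis acid-promoted intramolecular Diels–Alder reaction of (E,E)-1,7,9-decatrienes with a carbonyl group at the dienophile terminus, which gives trans-fused octalins. Ring A (C1, C2, C3, C4, C5, C10) is closed as the cyclohexene of the cycloaddition by the new bonds C1–C2 and C5–C10, and ring B (C5 to C10) is closed at the same time by C5–C10 across the four-carbon tether C6–C9 folded as a chair. C10 relative to C1: the E geometry of C1=C10 is transferred suprafacially, so the aroyl group and the C14 methyl end up cis (both β). C5 relative to C10: the aroyl-endo transition state, which Lewis acid complexation favours, leaves the tether exo and gives the trans ring fusion (5α-H). The absolute sense at all three centres comes from C7: in the chair-like tether the isopropenyl group is equatorial, which fixes the diene face that meets the dienophile. The step needs endo over exo, chair over boat, and reaction at the diene and not at the isolated isopropenyl group; the E,E geometry from steps 3 and 7, the single stereocentre on the tether and a proton-scavenging alkylaluminium chloride at low temperature are what secure them. C1 is α to the ketone, but its β substituent is equatorial, so the kinetic product is also the thermodynamic epimer.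

Step 10
Reactants: 15 1β-(2,3,4,6-tetramethoxybenzoyl)eudesma-3,11-diene
Product: 16 1β-(2-hydroxy-3,4,6-trimethoxybenzoyl)eudesma-3,11-diene
Conditions: BCl3 (1.2 equiv), CH2Cl2, −78 → −20 °C; cold aq. NaHCO3
Reagents that add atoms: none
Why: Chelation-controlled ortho-demethylation of an aryl ketone: boron is held between the carbonyl and an ortho methoxy oxygen and chloride removes that methyl group. Of the two ortho ethers, the one buttressed by the neighbouring methoxy group is twisted out of the ring plane, is the more basic oxygen and gains most from cleavage, so the phenol should appear at the position that becomes O1'; the alkenes are not expected to suffer at this temperature with a basic quench.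

Step 11
Reactants: 16 1β-(2-hydroxy-3,4,6-trimethoxybenzoyl)eudesma-3,11-diene
Product: 17 3α,4α-epoxy-1β-(2-hydroxy-3,4,6-trimethoxybenzoyl)eudesm-11-ene
Conditions: mCPBA (1.05 equiv), NaHCO3, CH2Cl2, −20 → 0 °C
Reagents that add atoms: mCPBA (3-chloroperoxybenzoic acid), OOC(=O)c1cccc(Cl)c1
Why: Prilezhaev epoxidation; the trisubstituted C3=C4 is more electron-rich than the isopropenyl group, and the axial 10β-methyl shields the β face, so the oxygen should arrive from the α face and set C4 (with C3 as a temporary centre). The hydrogen-bonded acylphenol is deactivated towards the peracid.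

Step 12
Reactants: 17 3α,4α-epoxy-1β-(2-hydroxy-3,4,6-trimethoxybenzoyl)eudesm-11-ene
Product: 18 1β-[hydroxy(2-hydroxy-3,4,6-trimethoxyphenyl)methyl]eudesm-11-en-4α-ol (both carbinol epimers)
Conditions: LiAlH4 (5 equiv), THF, 0 → 50 °C; aq. potassium sodium tartrate
Reagents that add atoms: none
Why: Hydride opens the trisubstituted epoxide by SN2 attack at the secondary C3 from the β face, so the C4–O bond and the 4α configuration are kept and C3 becomes CH2; attack at the tertiary C4, syn to the angular methyl, is not feasible. The same reagent reduces the ketone, and the configuration of the new benzylic carbinol is irrelevant because step 13 makes C4' trigonal.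

Step 13
Reactants: 18 1β-[hydroxy(2-hydroxy-3,4,6-trimethoxyphenyl)methyl]eudesm-11-en-4α-ol; 19 α-methoxystyrene
Product: 21 1β-(2'-methoxy-5',7',8'-trimethoxy-2'-phenylchroman-4'-yl)eudesm-11-en-4α-ol (methoxy cis to the eudesmyl group), via o-quinone methide 20 (not isolated)
Conditions: 19 (8 equiv), PhMe, 100 °C, sealed tube
Reagents that add atoms: none
Why: Thermal dehydration of the electron-rich o-hydroxybenzyl alcohol releases the o-quinone methide, which undergoes an inverse-electron-demand hetero-Diels–Alder addition with the enol ether; the nucleophilic CH2 terminus bonds to C4' and the carbonyl oxygen to C2'. Allylic 1,3-strain holds C1–H in the plane of the exocyclic C4'=C4a' bond, so one face of C4' is covered by the quaternary C10 with its axial methyl and the other only by the C2 methylene; approach past C2 gives the C4' configuration of the target. The configuration at C2' (methoxy endo expected) is of no consequence.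

Step 14
Reactants: 21 1β-(2'-methoxy-5',7',8'-trimethoxy-2'-phenylchroman-4'-yl)eudesm-11-en-4α-ol
Product: 22 1β-[(4'R)-5',7',8'-trimethoxy-2'-phenyl-4'H-chromen-4'-yl]eudesm-11-en-4α-ol (target; 1S,4R,5R,7R,10S in eudesmane numbering)
Conditions: PPTS (0.2 equiv), 5 Å MS, PhMe, 80 °C
Reagents that add atoms: none
Why: Acid-catalysed elimination of methanol from the mixed ketal: the oxocarbenium ion at C2', stabilised by the ring oxygen and the phenyl group, loses a C3' proton to give the conjugated enol ether, and the sieves take up the methanol. The ketal ionises far more readily than the tertiary alcohol under a pyridinium acid, and C4' is not involved.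

## Compound list

1 | (R)-limonene | CC1=CC[C@@H](CC1)C(C)=C | starting material
2 | (4R)-limonene 1,2-oxide, cis/trans mixture at C1/C2 | CC12OC1C[C@@H](CC2)C(C)=C | intermediate
3 | (4R)-limonene-1,2-diol | CC1(O)CC[C@H](CC1O)C(C)=C | intermediate (not isolated)
4 | (3R)-6-oxo-3-(prop-1-en-2-yl)heptanal | C=C(C)[C@H](CCC(C)=O)CC=O | intermediate
5 | (2E,5R)-2-methyl-8-oxo-5-(prop-1-en-2-yl)non-2-enal | C=C(C)[C@H](CCC(C)=O)C/C=C(C)/C=O | intermediate
6 | (5R,7E)-8-methyl-5-(prop-1-en-2-yl)deca-7,9-dien-2-one | C=C(C)[C@H](CCC(C)=O)C/C=C(C)/C=C | intermediate
7 | diethyl (5R,7E)-8-methyl-5-(prop-1-en-2-yl)deca-1,7,9-trien-2-yl phosphate | C=C(C)[C@H](CCC(=C)OP(=O)(OCC)OCC)C/C=C(C)/C=C | intermediate (not isolated)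
8 | (3E,6R)-3-methyl-6-(prop-1-en-2-yl)deca-1,3-dien-9-yne | C=C(C)[C@H](CCC#C)C/C=C(C)/C=C | intermediate
9 | 1,2,3,5-tetramethoxybenzene | COc1cc(OC)c(OC)c(OC)c1 | starting material
10 | N,N-dimethyl-(2,3,4,6-tetramethoxyphenyl)methaniminium chloride | C[N+](C)=Cc1c(OC)c(OC)c(OC)cc1OC.[Cl-] | intermediate (not isolated)
11 | 2,3,4,6-tetramethoxybenzaldehyde | O=Cc1c(OC)c(OC)c(OC)cc1OC | intermediate
12 | [(1E,5R,7E)-2,8-dimethyl-5-(prop-1-en-2-yl)deca-1,7,9-trien-1-yl]dimethylalumane | C=C(C)[C@H](CC/C(C)=C/[Al](C)C)C/C=C(C)/C=C | intermediate (not isolated)
13 | (2E,6R,8E)-3,9-dimethyl-6-(prop-1-en-2-yl)-1-(2,3,4,6-tetramethoxyphenyl)undeca-2,8,10-trien-1-ol, both C1 epimers | C=C(C)[C@H](CC/C(C)=C/C(O)c1c(OC)c(OC)c(OC)cc1OC)C/C=C(C)/C=C | intermediate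
14 | (2E,6R,8E)-3,9-dimethyl-6-(prop-1-en-2-yl)-1-(2,3,4,6-tetramethoxyphenyl)undeca-2,8,10-trien-1-one | C=C(C)[C@H](CC/C(C)=C/C(=O)c1c(OC)c(OC)c(OC)cc1OC)C/C=C(C)/C=C | intermediate
15 | 1β-(2,3,4,6-tetramethoxybenzoyl)eudesma-3,11-diene (5α-H, 7β-isopropenyl, 10β-methyl) | C=C(C)[C@@H]1CC[C@]2(C)[C@@H](C1)C(C)=CC[C@H]2C(=O)c1c(OC)c(OC)c(OC)cc1OC | intermediate
16 | 1β-(2-hydroxy-3,4,6-trimethoxybenzoyl)eudesma-3,11-diene | C=C(C)[C@@H]1CC[C@]2(C)[C@@H](C1)C(C)=CC[C@H]2C(=O)c1c(O)c(OC)c(OC)cc1OC | intermediate
17 | 3α,4α-epoxy-1β-(2-hydroxy-3,4,6-trimethoxybenzoyl)eudesm-11-ene | C=C(C)[C@@H]1CC[C@]2(C)[C@@H](C1)[C@](C)(O3)[C@H]3C[C@H]2C(=O)c1c(O)c(OC)c(OC)cc1OC | intermediate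
18 | 1β-[hydroxy(2-hydroxy-3,4,6-trimethoxyphenyl)methyl]eudesm-11-en-4α-ol, both carbinol epimers | C=C(C)[C@@H]1CC[C@]2(C)[C@@H](C1)[C@](C)(O)CC[C@H]2C(O)c1c(O)c(OC)c(OC)cc1OC | intermediate
19 | α-methoxystyrene | COC(=C)c1ccccc1 | starting material
20 | 6-[(4α-hydroxyeudesm-11-en-1β-yl)methylidene]-2,3,5-trimethoxycyclohexa-2,4-dien-1-one (o-quinone methide, alkene geometry open) | C=C(C)[C@@H]1CC[C@]2(C)[C@@H](C1)[C@](C)(O)CC[C@H]2C=C1C(=O)C(OC)=C(OC)C=C1OC | intermediate (not isolated)
21 | 1β-(2'-methoxy-5',7',8'-trimethoxy-2'-phenylchroman-4'-yl)eudesm-11-en-4α-ol, methoxy cis to the eudesmyl group | C=C(C)[C@@H]1CC[C@]2(C)[C@@H](C1)[C@](C)(O)CC[C@H]2[C@@H]1C[C@@](OC)(c2ccccc2)Oc2c(OC)c(OC)cc(OC)c21 | intermediate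
22 | 1β-[(4'R)-5',7',8'-trimethoxy-2'-phenyl-4'H-chromen-4'-yl]eudesm-11-en-4α-ol | C=C(C)[C@@H]1CC[C@]2(C)[C@@H](C1)[C@](C)(O)CC[C@H]2[C@@H]1C=C(c2ccccc2)Oc2c(OC)c(OC)cc(OC)c21 | target

## Step count and least certain steps

Total step count: 14. Longest linear sequence: 13 steps (steps 1–5 and 7–14 from 1; step 6 is a one-step side branch from 9).

**Step 9 (key step).** The β,β-disubstituted enone carries a bulky, electron-rich aroyl group and may be activated too weakly. In that case Lewis acid-induced oligomerisation of the 2-methyl-1,3-diene or a carbonyl-ene process at the isopropenyl group could outrun the cycloaddition. The endo-lying C10 methyl also meets the C4 methyl in the transition state, which may erode the endo (trans) selectivity.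
Fallback, from 8 back to 15: carboalumination as in step 7 (through 12) and trapping with paraformaldehyde would give the allylic alcohol F1, and MnO2 the trienal F2. Its Me2AlCl-promoted or thermal intramolecular Diels–Alder reaction, with a smaller and stronger activating group but the same E geometry and endo logic, would give 1β-formyleudesma-3,11-diene F3. Ortho-lithiation of 9 (n-BuLi, TMEDA, between two methoxy groups) gives 2,3,4,6-tetramethoxyphenyllithium F4, which adds to F3 to give the carbinol F5; Dess–Martin oxidation returns 15.

**Step 13.** At the temperature of the thermal dehydration the quinone methide may escape by a 1,5-hydrogen shift from C1 (to a 2-alkenylphenol) or by oligomerisation before the enol ether reacts. The facial selectivity at C4' may also be lower than the allylic-strain model predicts.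
Fallback, from 18 back to 21: phenol-selective acylation (Boc2O, catalytic DMAP, CH2Cl2, 0 °C) would give the aryl tert-butyl carbonate F6. Deprotonation of its benzylic hydroxyl with t-BuMgCl at −78 °C in the presence of 19 moves the Boc group to the benzylic oxygen and expels it, so that 20 forms and is trapped far below room temperature in a magnesium-templated cycloaddition, giving 21.

**Step 12.** Hydride has to enter C3 against the preference for diaxial epoxide opening, which is slow. Under forcing conditions the aluminium alkoxide of the electron-rich o-hydroxybenzyl alcohol may ionise and be reduced further at C4', or the epoxide may rearrange under Lewis acid assistance.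
Fallback, from 17 back to 21: NaBH4 (MeOH, 0 °C) reduces only the ketone to the epoxy diol F7. Heating with 19 as in step 13 passes through the epoxy o-quinone methide F8 to the epoxy ketal F9. LiEt3BH (THF, rt) then opens the epoxide at C3 with no benzylic alkoxide left to over-reduce, and gives 21.

**Step 10.** Cleavage may occur at the other ortho methyl ether (next to the aryl C–H), which would lead to the isomeric trimethoxy pattern, or at both; addition of HCl to the alkenes on work-up is a lesser risk.
Fallback, from 11 back to 16: the regiochemistry is settled before any terpene material is committed. BCl3 on 11 gives 2-hydroxy-3,4,6-trimethoxybenzaldehyde F10, whose constitution can be proven and any isomer removed, and BnBr/K2CO3 gives 2-(benzyloxy)-3,4,6-trimethoxybenzaldehyde F11. Steps 7 to 9 are then run as before (through 12) to give the benzyloxy carbinol F12, the benzyloxy trienone F13 and the benzyloxy cycloadduct F14. BCl3 with pentamethylbenzene at −78 °C removes the benzyl group selectively and gives 16.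

**Step 7.** Transfer of the alkenyl group from aluminium to the hindered, electron-rich aldehyde may be sluggish, so that methyl transfer from residual methylalanes or hydride transfer of the Meerwein–Ponndorf type competes.
Fallback, from 8 back to 13: the same carboalumination followed by iodinolysis (I2, THF, −30 °C) would give the (E)-alkenyl iodide F15. A Nozaki–Hiyama–Kishi coupling with 11 (CrCl2, catalytic NiCl2, DMSO, rt), which is tolerant of hindered aldehydes and of the alkenes, would give 13.

## Further compounds

F1 | step 9 | (2E,6R,8E)-3,9-dimethyl-6-(prop-1-en-2-yl)undeca-2,8,10-trien-1-ol | C=C(C)[C@H](CC/C(C)=C/CO)C/C=C(C)/C=C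
F2 | step 9 | (2E,6R,8E)-3,9-dimethyl-6-(prop-1-en-2-yl)undeca-2,8,10-trienal | C=C(C)[C@H](CC/C(C)=C/C=O)C/C=C(C)/C=C
F3 | step 9 | 1β-formyleudesma-3,11-diene | C=C(C)[C@@H]1CC[C@]2(C)[C@@H](C1)C(C)=CC[C@H]2C=O
F4 | step 9 | 2,3,4,6-tetramethoxyphenyllithium | [Li]c1c(OC)c(OC)c(OC)cc1OC
F5 | step 9 | 1β-[hydroxy(2,3,4,6-tetramethoxyphenyl)methyl]eudesma-3,11-diene | C=C(C)[C@@H]1CC[C@]2(C)[C@@H](C1)C(C)=CC[C@H]2C(O)c1c(OC)c(OC)c(OC)cc1OC
F6 | step 13 | tert-butyl 2-[hydroxy(4α-hydroxyeudesm-11-en-1β-yl)methyl]-3,5,6-trimethoxyphenyl carbonate | C=C(C)[C@@H]1CC[C@]2(C)[C@@H](C1)[C@](C)(O)CC[C@H]2C(O)c1c(OC(=O)OC(C)(C)C)c(OC)c(OC)cc1OC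
F7 | step 12 | 3α,4α-epoxy-1β-[hydroxy(2-hydroxy-3,4,6-trimethoxyphenyl)methyl]eudesm-11-ene | C=C(C)[C@@H]1CC[C@]2(C)[C@@H](C1)[C@](C)(O3)[C@H]3C[C@H]2C(O)c1c(O)c(OC)c(OC)cc1OC
F8 | step 12 | 6-[(3α,4α-epoxyeudesm-11-en-1β-yl)methylidene]-2,3,5-trimethoxycyclohexa-2,4-dien-1-one | C=C(C)[C@@H]1CC[C@]2(C)[C@@H](C1)[C@](C)(O3)[C@H]3C[C@H]2C=C1C(=O)C(OC)=C(OC)C=C1OC
F9 | step 12 | 3α,4α-epoxy-1β-(2'-methoxy-5',7',8'-trimethoxy-2'-phenylchroman-4'-yl)eudesm-11-ene | C=C(C)[C@@H]1CC[C@]2(C)[C@@H](C1)[C@](C)(O3)[C@H]3C[C@H]2[C@@H]1C[C@@](OC)(c2ccccc2)Oc2c(OC)c(OC)cc(OC)c21
F10 | step 10 | 2-hydroxy-3,4,6-trimethoxybenzaldehyde | O=Cc1c(O)c(OC)c(OC)cc1OC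
F11 | step 10 | 2-(benzyloxy)-3,4,6-trimethoxybenzaldehyde | O=Cc1c(OCc2ccccc2)c(OC)c(OC)cc1OC
F12 | step 10 | (2E,6R,8E)-1-[2-(benzyloxy)-3,4,6-trimethoxyphenyl]-3,9-dimethyl-6-(prop-1-en-2-yl)undeca-2,8,10-trien-1-ol | C=C(C)[C@H](CC/C(C)=C/C(O)c1c(OCc2ccccc2)c(OC)c(OC)cc1OC)C/C=C(C)/C=C
F13 | step 10 | (2E,6R,8E)-1-[2-(benzyloxy)-3,4,6-trimethoxyphenyl]-3,9-dimethyl-6-(prop-1-en-2-yl)undeca-2,8,10-trien-1-one | C=C(C)[C@H](CC/C(C)=C/C(=O)c1c(OCc2ccccc2)c(OC)c(OC)cc1OC)C/C=C(C)/C=C
F14 | step 10 | 1β-[2-(benzyloxy)-3,4,6-trimethoxybenzoyl]eudesma-3,11-diene | C=C(C)[C@@H]1CC[C@]2(C)[C@@H](C1)C(C)=CC[C@H]2C(=O)c1c(OCc2ccccc2)c(OC)c(OC)cc1OC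
F15 | step 7 | (1E,5R,7E)-1-iodo-2,8-dimethyl-5-(prop-1-en-2-yl)deca-1,7,9-triene | C=C(C)[C@H](CC/C(C)=C/I)C/C=C(C)/C=C
A1 | alternative 1 | Hagemann's ester (ethyl 2-methyl-4-oxocyclohex-2-ene-1-carboxylate) | CCOC(=O)C1CCC(=O)C=C1C
A2 | alternative 1 | ethyl 3-[4-iodo-2-(2-methyl-1,3-dioxolan-2-yl)butyl]-2-methyl-4-oxocyclohex-2-ene-1-carboxylate (side-chain centre as C7 of the target, ring centre open) | CC1(OCCO1)[C@H](CCI)CC1=C(C)C(CCC1=O)C(=O)OCC
A3 | alternative 1 | trans-fused 4-oxo decalin with 1β-ester, 10β-methyl and C7 acetyl ketal | CC1(OCCO1)[C@@H]1CC[C@]2(C)[C@@H](C1)C(=O)CC[C@H]2C(=O)OCC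
A4 | alternative 2 | 1β-[2-(tert-butoxycarbonyloxy)-3,4,6-trimethoxybenzoyl]eudesm-11-en-4α-ol | C=C(C)[C@@H]1CC[C@]2(C)[C@@H](C1)[C@](C)(O)CC[C@H]2C(=O)c1c(OC(=O)OC(C)(C)C)c(OC)c(OC)cc1OC
A5 | alternative 2 | α-methoxystyrene | COC(=C)c1ccccc1
A6 | alternative 2 | 6-[(4α-hydroxyeudesm-11-en-1β-yl)methylidene]-2,3,5-trimethoxycyclohexa-2,4-dien-1-one | C=C(C)[C@@H]1CC[C@]2(C)[C@@H](C1)[C@](C)(O)CC[C@H]2C=C1C(=O)C(OC)=C(OC)C=C1OC
A7 | alternative 2 | 1β-(2'-methoxy-5',7',8'-trimethoxy-2'-phenylchroman-4'-yl)eudesm-11-en-4α-ol, methoxy cis to the eudesmyl group | C=C(C)[C@@H]1CC[C@]2(C)[C@@H](C1)[C@](C)(O)CC[C@H]2[C@@H]1C[C@@](OC)(c2ccccc2)Oc2c(OC)c(OC)cc(OC)c21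
A8 | alternative 3 | 2-[1-(4α-hydroxyeudesm-11-en-1β-yl)-3-oxo-3-phenylpropyl]-5-methoxy-1,4-benzoquinone | C=C(C)[C@@H]1CC[C@]2(C)[C@@H](C1)[C@](C)(O)CC[C@H]2[C@H](CC(=O)c1ccccc1)C1=CC(=O)C(OC)=CC1=O
A9 | alternative 3 | 1β-(5',8'-dihydroxy-7'-methoxy-2'-phenyl-4'H-chromen-4'-yl)eudesm-11-en-4α-ol | C=C(C)[C@@H]1CC[C@]2(C)[C@@H](C1)[C@](C)(O)CC[C@H]2[C@@H]1C=C(c2ccccc2)Oc2c(O)c(OC)cc(O)c21
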